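**Assumptions (one line):** (E)-4-chloro-2-methylbut-2-en-1-ol and 2-(TBDPSO)acetaldehyde are commercial, and the Ir/amine catalyst pair can be chosen to give the i(R), a(R) diastereomer matched to (S)-citronellal. Labels a–i and s are ring atoms a–i plus the side-chain CH(CH3). The route has not been tested; the ring-closing step (12) and the Ir/amine allylation (5) are unprecedented.

## Retrosynthetic overview
1. Target ← lipase-selective O-acetylation ← MnO2 oxidation of the allylic CH2OH ← global desilylation ← stereoselective reduction of the ring ketone at C(h) ← dithiane hydrolysis.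
2. The only ring (nine-membered) is closed once, at C(g)–C(h), by intramolecular Corey–Seebach alkylation of a lithiodithiane with an E-allylic bromide. Both alkenes and all sp3 stereocentres except C(h) are already in place, and C(h) is set by ketone reduction.
3. The precursor comes from (S)-citronellal (gives C(s), C(i), C(h)). Ir/enamine α-allylation with an MBH carbonate sets C(i) and C(a) and adds the acrylate. Cross-metathesis with a preformed E-isoprenoid skipped-diene unit then gives the Z(ring) enoate and the E-trisubstituted alkene.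

## Route

**Step 1**
Reactants: 1 (E)-4-chloro-2-methylbut-2-en-1-ol
Product: 2 TBS ether of 1
Conditions: TBSCl, imidazole, DMF, 0 °C → rt
Reagents that add atoms: TBSCl, CC(C)(C)[Si](C)(C)Cl
Why: Silylation of a primary alcohol; there is no stereocentre and the E-alkene is untouched.

**Step 2**
Reactants: 2; vinylmagnesium bromide
Product: 3 (2E)-2-methylhexa-2,5-dienyl TBS ether
Conditions: CH2=CHMgBr, CuI (10 mol%), THF, –30 °C
Reagents that add atoms: vinylmagnesium bromide, C=C[Mg]Br
Why: Cu-catalysed SN2 at the primary CH2Cl; SN2′ is blocked because the γ-carbon is tertiary. The E geometry is retained, so the cross-metathesis partner carries the finished E-alkene (d/g trans).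

**Step 3**
Reactants: 4 2-(TBDPSO)acetaldehyde; 5 methyl acrylate
Product: 6 racemic MBH adduct
Conditions: DABCO (20 mol%), MeOH, rt
Reagents that add atoms: none
Why: Morita–Baylis–Hillman reaction. The carbinol stereocentre is racemic and is destroyed later in the π-allyl, so it does not matter.

**Step 4**
Reactants: 6
Product: 7 MBH Boc-carbonate
Conditions: Boc2O, DMAP, CH2Cl2, 0 °C
Reagents that add atoms: Boc2O, CC(C)(C)OC(=O)OC(=O)OC(C)(C)C
Why: O-acylation makes the alcohol an Ir-π-allyl precursor.

**Step 5**
Reactants: 8 (S)-citronellal; 7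
Product: 9 α-allylated aldehyde, OHC(h)–C(i)(s)–C(a)(CH2OTBDPS)–C(CO2Me)=CH2
Conditions: [Ir(cod)Cl]2 (2 mol%), chiral P,olefin ligand, diarylprolinol TMS ether (20 mol%), acid additive, dioxane, 25 °C
Reagents that add atoms: none
Why: Proposed new method: Carreira-type Ir/enamine dual catalysis, here with a racemic MBH carbonate as the Ir-π-allyl electrophile. The enamine of citronellal attacks the more substituted π-allyl terminus (branched selectivity with Ir) and leaves the acrylate intact. Amine and Ir ligand chirality are stereodivergent and set i(R) and a(R) relative to the existing s(S).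

**Step 6**
Reactants: 9; 3
Product: 10 (E)-enoate, b(CO2Me)=c–d–e=f(Me)–g–OTBS
Conditions: Hoveyda–Grubbs II (5 mol%), CH2Cl2, 40 °C, 3 equiv 3
Reagents that add atoms: none
Why: Cross-metathesis of a 1,1-disubstituted acrylate with a type I terminal alkene. The thermodynamic enoate has CO2Me trans to d, which places a cis to d (the ring-Z relationship in the target). The trisubstituted alkenes are type III and are not expected to react.

**Step 7**
Reactants: 10
Product: 11 1,3-dithiane at C(h)
Conditions: HS(CH2)3SH, I2 (5 mol%), CH2Cl2, 0 °C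
Reagents that add atoms: propane-1,3-dithiol, SCCCS
Why: Thioacetalisation masks the aldehyde as an acyl-anion equivalent and removes the enolisable α-CH next to C(i), so C(i) cannot epimerise later.

**Step 8**
Reactants: 11
Product: 12 allylic alcohol, C(b)–CH2OH
Conditions: DIBAL-H (3 equiv), CH2Cl2, –78 °C
Reagents that add atoms: none
Why: The enoate is reduced to the allylic alcohol so that it cannot react with the dithiane anion in Step 12.

**Step 9**
Reactants: 12
Product: 13 TBDPS ether at C(b)–CH2O
Conditions: TBDPSCl, imidazole, DMAP, DMF, 40 °C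
Reagents that add atoms: TBDPSCl, CC(C)(C)[Si](c1ccccc1)(c1ccccc1)Cl
Why: Protects the allylic alcohol with a group that is stable to the acidic selective TBS removal in Step 10.

**Step 10**
Reactants: 13
Product: 14 allylic alcohol at C(g)
Conditions: CSA (0.2 equiv), MeOH/CH2Cl2, 0 °C
Reagents that add atoms: none
Why: Acid methanolysis removes the primary TBS ether faster than the two TBDPS ethers.

**Step 11**
Reactants: 14
Product: 15 E-allylic bromide
Conditions: PPh3, CBr4, CH2Cl2, 0 °C; used immediately
Reagents that add atoms: CBr4, BrC(Br)(Br)Br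
Why: Appel bromination by SN2 at a primary carbon, with no allylic transposition. The alkene geometry is retained.

**Step 12**
Reactants: 15
Product: 16 nine-membered ring dithiane
Conditions: n-BuLi (1.1 equiv), THF/HMPA, –78 → –20 °C, 1–2 mM, syringe-pump addition over 6 h
Reagents that add atoms: none
Why: Proposed new method: intramolecular Corey–Seebach macro-alkylation with an E-trisubstituted allylic bromide. SN2 at the primary terminus g closes the C(g)–C(h) bond and leaves both alkenes and the three stereocentres untouched. The a/d-cis enoate geometry is pre-organised for the ring. The dithiane carbon is not stereogenic. The closest known reaction is intramolecular dithiane alkylation with halides (medium and large rings). The main competing pathways are SN2′ at C(e), which would give a seven-membered ring, and attack of BuLi on the bromide.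

**Step 13**
Reactants: 16
Product: 17 ring ketone at C(h)
Conditions: MeI (20 equiv), NaHCO3, MeCN/H2O (9:1), 50 °C
Reagents that add atoms: water (source of the ketone O), O
Why: S-methylation followed by hydrolysis of the dithiane under mild, non-oxidative conditions. This avoids attack on the alkenes and avoids epimerising C(i).

**Step 14**
Reactants: 17
Product: 18 alcohol with C(h) as S
Conditions: L-Selectride, THF, –78 °C
Reagents that add atoms: none
Why: Hydride is delivered to the exterior face of the ring, anti to the neighbouring C(i) substituent. The new C(h) stereocentre is set by this substrate control. The opposite face is the fallback (see risks).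

**Step 15**
Reactants: 18
Product: 19 triol
Conditions: TBAF, THF, 0 °C → rt
Reagents that add atoms: none
Why: Global desilylation; no stereocentre is touched.

**Step 16**
Reactants: 19
Product: 20 enal with free CH2OH and free C(h)–OH
Conditions: MnO2 (20 equiv), CH2Cl2, rt
Reagents that add atoms: none
Why: MnO2 oxidises only the allylic CH2OH. The homoallylic C(a)–CH2OH and the C(h)–OH are inert, and the alkene geometries are retained.

**Step 17**
Reactants: 20; vinyl acetate
Product: 21 target
Conditions: vinyl acetate, Novozym 435, TBME, rt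
Reagents that add atoms: vinyl acetate, C=COC(C)=O
Why: Lipase-catalysed transesterification acetylates the primary CH2OH selectively over the secondary alcohol and does not touch the enal.

## Compound list
1 | (2E)-4-chloro-2-methylbut-2-en-1-ol | ClC/C=C(\C)CO | starting material
2 | TBS ether of 1 | ClC/C=C(\C)CO[Si](C)(C)C(C)(C)C | intermediate
3 | tert-butyldimethyl{[(2E)-2-methylhexa-2,5-dien-1-yl]oxy}silane | C=CC/C=C(\C)CO[Si](C)(C)C(C)(C)C | intermediate
4 | 2-(TBDPSO)acetaldehyde | O=CCO[Si](c1ccccc1)(c1ccccc1)C(C)(C)C | starting material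
5 | methyl acrylate | C=CC(=O)OC | starting material
6 | racemic MBH adduct | C=C(C(=O)OC)C(O)CO[Si](c1ccccc1)(c1ccccc1)C(C)(C)C | intermediate
7 | racemic MBH Boc-carbonate | C=C(C(=O)OC)C(OC(=O)OC(C)(C)C)CO[Si](c1ccccc1)(c1ccccc1)C(C)(C)C | intermediate
8 | (S)-citronellal, (3S)-3,7-dimethyloct-6-enal | C[C@@H](CCC=C(C)C)CC=O | starting material
9 | α-allylated aldehyde (i R, a R, s S) | O=C[C@@H]([C@@H](CO[Si](c1ccccc1)(c1ccccc1)C(C)(C)C)C(=C)C(=O)OC)[C@@H](C)CCC=C(C)C | intermediate
10 | cross-metathesis enoate | O=C[C@@H]([C@@H](CO[Si](c1ccccc1)(c1ccccc1)C(C)(C)C)/C(C(=O)OC)=C\C/C=C(\C)CO[Si](C)(C)C(C)(C)C)[C@@H](C)CCC=C(C)C | intermediate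
11 | dithiane of 10 | C2(SCCCS2)[C@@H]([C@@H](CO[Si](c1ccccc1)(c1ccccc1)C(C)(C)C)/C(C(=O)OC)=C\C/C=C(\C)CO[Si](C)(C)C(C)(C)C)[C@@H](C)CCC=C(C)C | intermediate
12 | allylic alcohol at C(b) | C2(SCCCS2)[C@@H]([C@@H](CO[Si](c1ccccc1)(c1ccccc1)C(C)(C)C)/C(CO)=C\C/C=C(\C)CO[Si](C)(C)C(C)(C)C)[C@@H](C)CCC=C(C)C | intermediate
13 | bis-TBDPS, g-OTBS | C2(SCCCS2)[C@@H]([C@@H](CO[Si](c1ccccc1)(c1ccccc1)C(C)(C)C)/C(CO[Si](c1ccccc1)(c1ccccc1)C(C)(C)C)=C\C/C=C(\C)CO[Si](C)(C)C(C)(C)C)[C@@H](C)CCC=C(C)C | intermediate
14 | g-alcohol | C2(SCCCS2)[C@@H]([C@@H](CO[Si](c1ccccc1)(c1ccccc1)C(C)(C)C)/C(CO[Si](c1ccccc1)(c1ccccc1)C(C)(C)C)=C\C/C=C(\C)CO)[C@@H](C)CCC=C(C)C | intermediate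
15 | E-allylic bromide | C2(SCCCS2)[C@@H]([C@@H](CO[Si](c1ccccc1)(c1ccccc1)C(C)(C)C)/C(CO[Si](c1ccccc1)(c1ccccc1)C(C)(C)C)=C\C/C=C(\C)CBr)[C@@H](C)CCC=C(C)C | intermediate
16 | nine-membered ring dithiane | CC(C)(C)[Si](c1ccccc1)(c1ccccc1)OC[C@H]1/C(CO[Si](c2ccccc2)(c2ccccc2)C(C)(C)C)=C\C/C=C(\C)CC3(SCCCS3)[C@@H]1[C@@H](C)CCC=C(C)C | intermediate
17 | ring ketone | CC(C)(C)[Si](c1ccccc1)(c1ccccc1)OC[C@H]1/C(CO[Si](c2ccccc2)(c2ccccc2)C(C)(C)C)=C\C/C=C(\C)CC(=O)[C@@H]1[C@@H](C)CCC=C(C)C | intermediate
18 | ring alcohol, bis-TBDPS | CC(C)(C)[Si](c1ccccc1)(c1ccccc1)OC[C@H]1/C(CO[Si](c2ccccc2)(c2ccccc2)C(C)(C)C)=C\C/C=C(\C)C[C@H](O)[C@@H]1[C@@H](C)CCC=C(C)C | intermediate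
19 | triol | OC[C@H]1/C(CO)=C\C/C=C(\C)C[C@H](O)[C@@H]1[C@@H](C)CCC=C(C)C | intermediate
20 | enal, free CH2OH | OC[C@H]1/C(C=O)=C\C/C=C(\C)C[C@H](O)[C@@H]1[C@@H](C)CCC=C(C)C | intermediate
21 | Hydroxyacetyldictyolal | CC(=O)OC[C@H]1/C(C=O)=C\C/C=C(\C)C[C@H](O)[C@@H]1[C@@H](C)CCC=C(C)C | target

## Summary
Total steps: 17. Longest linear sequence: 15 (from 4: steps 3, 4, 5 … 17).

**Three steps most likely to fail, with fallbacks**
1. **Step 12 (macro-alkylation):** the nine-membered ring with an E- and a Z-alkene may not close, SN2′ to the seven-membered ring may dominate, or BuLi may attack the allylic bromide. Fallback: drop the dithiane and form C(g)–C(h) and the E-alkene with a Still [2,3]-Wittig ring expansion of an eight-membered cyclic ether that carries an α-stannyl ether at C(h) and an isopropenyl group at C(e).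
2. **Step 5 (Ir/amine allylation with an MBH carbonate):** this combination is unprecedented and dr may be poor. Fallback: Hayashi–Jørgensen Michael addition of (S)-citronellal to (E)-3-(TBDPSO)-1-nitropropene, which is syn-selective. Then convert CH2NO2 by Nef, MeOCH=PPh3 homologation and hydrolysis, and form the enal by aldol condensation.
3. **Step 14 (ketone reduction):** the facial selectivity on the flexible nine-membered ring is uncertain. Fallback: oxidise any wrong epimer back to the ketone and invert it by Mitsunobu with p-nitrobenzoic acid followed by hydrolysis. Alternatively set C(h) in the acyclic series before ring closure by Marshall propargylation of the aldehyde.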